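## Retrosynthetic overview

1. Ring B (the quinone ring) is formed last: the target opens to a chiral p-quinone monoketal (ring A precursor) and 2,5-bis(trimethylsilyloxy)furan. A [4+2] addition followed by loss of methanol leaves OMe beside the side chain and OH across the ring.
2. The senecioate ester is disconnected to the free carbinol (Steglich), and the monoketal to a 4-methoxyphenol (PhI(OAc)2, MeOH).
3. The prenyl group is disconnected to an allyl group (cross-metathesis with 2-methylbut-2-ene).
4. The (R)-carbinol comes from chiral phosphoric acid-catalysed allylboration of achiral 5-hydroxy-2-methoxybenzaldehyde.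
5. Ring order: ring A is bought as the benzene ring; ring B is the only ring made (step 5).

Assumption: every compound marked "starting material" in the list is taken to be purchasable.

## Route

**Step 1**
Reactants: 1 5-hydroxy-2-methoxybenzaldehyde; 2 2-allyl-4,4,5,5-tetramethyl-1,3,2-dioxaborolane
Product: 4 3-[(1R)-1-hydroxybut-3-en-1-yl]-4-methoxyphenol, via pinacol borate ester 3 (not isolated)
Conditions: (R)-TRIP [(R)-3,3'-bis(2,4,6-triisopropylphenyl)-1,1'-binaphthyl-2,2'-diyl hydrogen phosphate] (5 mol%), PhMe/CH2Cl2 4:1, −30 °C, 36 h; aq. NaHCO3 work-up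
Reagents that add atoms: 2-allyl-4,4,5,5-tetramethyl-1,3,2-dioxaborolane, C=CCB1OC(C)(C)C(C)(C)O1
Why: Chiral phosphoric acid-catalysed allylboration: the acid hydrogen-bonds to a boronate oxygen and to the formyl C–H in a closed chair transition state, so (R)-TRIP delivers the allyl group to the Re face of the aryl aldehyde and sets the (R)-carbinol (the only stereocentre), with the remote phenol and the ortho-OMe group as spectators.

**Step 2**
Reactants: 4 3-[(1R)-1-hydroxybut-3-en-1-yl]-4-methoxyphenol; 5 2-methylbut-2-ene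
Product: 6 3-[(1R)-1-hydroxy-4-methylpent-3-en-1-yl]-4-methoxyphenol
Conditions: second-generation Grubbs catalyst RuCl2(=CHPh)(PCy3)(H2IMes) (4 mol%), 2-methylbut-2-ene/CH2Cl2 1:1, 40 °C (sealed), 12 h
Reagents that add atoms: 2-methylbut-2-ene, CC=C(C)C
Why: Olefin cross-metathesis: the terminal alkene exchanges its CH2 for the isopropylidene unit of the excess trisubstituted alkene with loss of propene, while phenol, carbinol and stereocentre are untouched.

**Step 3**
Reactants: 6 3-[(1R)-1-hydroxy-4-methylpent-3-en-1-yl]-4-methoxyphenol; 7 methanol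
Product: 8 3-[(1R)-1-hydroxy-4-methylpent-3-en-1-yl]-4,4-dimethoxycyclohexa-2,5-dien-1-one
Conditions: PhI(OAc)2 (1.05 equiv), MeOH, 0 °C, 20 min; NaHCO3 quench
Reagents that add atoms: methanol, CO
Why: Oxidative dearomatisation of a 4-methoxyphenol (quinone monoketal synthesis with a hypervalent iodine reagent): methanol traps the phenoxonium ion at the OMe-bearing para carbon, which differentiates the two ring A oxygens (ketal carbon beside the side chain, carbonyl remote), and neither the alkene nor the secondary alcohol is oxidised.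

**Step 4**
Reactants: 8 3-[(1R)-1-hydroxy-4-methylpent-3-en-1-yl]-4,4-dimethoxycyclohexa-2,5-dien-1-one; 9 3-methylbut-2-enoic acid
Product: 11 (1R)-1-(6,6-dimethoxy-3-oxocyclohexa-1,4-dien-1-yl)-4-methylpent-3-en-1-yl 3-methylbut-2-enoate, via O-acylisourea 10 (not isolated)
Conditions: DCC (1.5 equiv), 4-(dimethylamino)pyridine (20 mol%), CH2Cl2, 0 °C to rt, 6 h
Reagents that add atoms: 3-methylbut-2-enoic acid, CC(C)=CC(=O)O
Why: Steglich esterification: the alcohol is acylated on oxygen, so the C–O bond of the stereocentre is not broken (retention), and the neutral conditions spare the acid-labile ketal.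

**Step 5**
Reactants: 11 (1R)-1-(6,6-dimethoxy-3-oxocyclohexa-1,4-dien-1-yl)-4-methylpent-3-en-1-yl 3-methylbut-2-enoate; 12 2,5-bis(trimethylsilyloxy)furan
Product: 15 (R)-5-hydroxy-8-methoxy-7-[4-methyl-1-(3-methylbut-2-enoyloxy)pent-3-en-1-yl]naphthalene-1,4-dione, via silylated oxa-bridged cycloadduct 13 (not isolated), via dihydronaphthalenetrione ketal 14 (not isolated)
Conditions: 12 (2 equiv), PhMe (2 M), 60 °C, argon, 16 h; then MeOH, Et3N, 0 °C to rt
Reagents that add atoms: 2,5-bis(trimethylsilyloxy)furan, C[Si](C)(C)Oc1ccc(O[Si](C)(C)C)o1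
Why: Proposed new method: a thermal Diels–Alder reaction of the very electron-rich bis(silyloxy)furan across the unsubstituted C4=C5 enone bond of 11 (the other enone bond is blocked by the branched side chain) gives 13; methanolysis of the two bridgehead silyl ketals unveils the ene-1,4-dione of ring B (14), whose C8a–H is now alpha to a carbonyl, so E1cB loss of one ketal methoxy group and enolisation of the C5 ketone aromatise ring A, leaving OMe beside the side chain, OH across the ring and ring B at the quinone level without any external oxidant and without touching the stereocentre; the closest known reactions are the Diels–Alder reaction of 2,5-bis(silyloxy)furans with quinones to give naphthazarins and the anionic phthalide annulation of quinone monoketals, which ends in the same methanol-loss aromatisation to a 1-hydroxy-4-methoxy arene.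

## Compound list

1 | 5-hydroxy-2-methoxybenzaldehyde | COc1ccc(O)cc1C=O | starting material
2 | 2-allyl-4,4,5,5-tetramethyl-1,3,2-dioxaborolane (allylboronic acid pinacol ester) | C=CCB1OC(C)(C)C(C)(C)O1 | starting material
3 | 2-{[(1R)-1-(5-hydroxy-2-methoxyphenyl)but-3-en-1-yl]oxy}-4,4,5,5-tetramethyl-1,3,2-dioxaborolane (not isolated) | COc1ccc(O)cc1[C@@H](CC=C)OB1OC(C)(C)C(C)(C)O1 | intermediate
4 | 3-[(1R)-1-hydroxybut-3-en-1-yl]-4-methoxyphenol | COc1ccc(O)cc1[C@@H](CC=C)O | intermediate
5 | 2-methylbut-2-ene | CC=C(C)C | starting material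
6 | 3-[(1R)-1-hydroxy-4-methylpent-3-en-1-yl]-4-methoxyphenol | COc1ccc(O)cc1[C@@H](CC=C(C)C)O | intermediate
7 | methanol | CO | starting material
8 | 3-[(1R)-1-hydroxy-4-methylpent-3-en-1-yl]-4,4-dimethoxycyclohexa-2,5-dien-1-one | COC1(OC)C=CC(=O)C=C1[C@@H](CC=C(C)C)O | intermediate
9 | 3-methylbut-2-enoic acid | CC(C)=CC(=O)O | starting material
10 | N,N'-dicyclohexyl-O-(3-methylbut-2-enoyl)isourea (not isolated) | CC(C)=CC(=O)OC(=NC1CCCCC1)NC1CCCCC1 | intermediate
11 | (1R)-1-(6,6-dimethoxy-3-oxocyclohexa-1,4-dien-1-yl)-4-methylpent-3-en-1-yl 3-methylbut-2-enoate | COC1(OC)C=CC(=O)C=C1[C@@H](CC=C(C)C)OC(=O)C=C(C)C | intermediate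
12 | 2,5-bis(trimethylsilyloxy)furan | C[Si](C)(C)Oc1ccc(O[Si](C)(C)C)o1 | starting material
13 | (1R)-1-[8,8-dimethoxy-5-oxo-1,4-bis(trimethylsilyloxy)-1,4,4a,5,8,8a-hexahydro-1,4-epoxynaphthalen-7-yl]-4-methylpent-3-en-1-yl 3-methylbut-2-enoate (not isolated; mixture of ring-fusion diastereomers, only the side-chain centre is defined) | O=C1C=C([C@@H](CC=C(C)C)OC(=O)C=C(C)C)C(OC)(OC)C2C1C1(O[Si](C)(C)C)C=CC2(O[Si](C)(C)C)O1 | intermediate
14 | (1R)-1-(8,8-dimethoxy-1,4,5-trioxo-1,4,4a,5,8,8a-hexahydronaphthalen-7-yl)-4-methylpent-3-en-1-yl 3-methylbut-2-enoate (not isolated; ring-fusion centres undefined) | O=C1C=C([C@@H](CC=C(C)C)OC(=O)C=C(C)C)C(OC)(OC)C2C1C(=O)C=CC2=O | intermediate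
15 | (R)-5-hydroxy-8-methoxy-7-[4-methyl-1-(3-methylbut-2-enoyloxy)pent-3-en-1-yl]naphthalene-1,4-dione | COc1c([C@@H](CC=C(C)C)OC(=O)C=C(C)C)cc(O)c2c1C(=O)C=CC2=O | target

## Count and risks

Total steps: 5. Longest linear sequence: 5 steps (1 to 15).

**Step 5 (proposed new step).** The monoketal may be too weak a dienophile. Lewis acids cannot be used to help, because they divert the furan to attack through C3 and ionise the ketal. Aqueous acid must also be avoided, because ketal hydrolysis would erase the OMe/OH differentiation.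

The fallback uses known chemistry; it sets out from 11 and comes back at 15. The ketal of 11 is hydrolysed (aqueous AcOH, THF) to the benzoquinone 2-[(1R)-4-methyl-1-(3-methylbut-2-enoyloxy)pent-3-en-1-yl]cyclohexa-2,5-diene-1,4-dione F1. Its Diels–Alder reaction with 12, the established quinone version of this cycloaddition, gives the silylated cycloadduct (1R)-1-[5,8-dioxo-1,4-bis(trimethylsilyloxy)-1,4,4a,5,8,8a-hexahydro-1,4-epoxynaphthalen-6-yl]-4-methylpent-3-en-1-yl 3-methylbut-2-enoate F2. Methanolysis (MeOH, Et3N) lets this tautomerise to the naphthazarin (1R)-1-(5,8-dihydroxy-1,4-dioxo-1,4-dihydronaphthalen-2-yl)-4-methylpent-3-en-1-yl 3-methylbut-2-enoate F3. Mono-O-methylation (MeI, Ag2O, CHCl3) then gives 15 together with its O-methyl regioisomers, from which it is separated by preparative HPLC (15 is recognised by the NOE between OMe and the carbinol H). This fallback gives up the regiocontrol of the monoketal, and 15, methylated on the most hindered oxygen, is expected to be a minor isomer, so it is a supply route of last resort.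

**Step 1.** The free phenol can compete for the phosphoryl oxygen of the catalyst, and the ortho-OMe aldehyde is hindered, so the ee may be low; the poor solubility of 1 at −30 °C may also slow the reaction.

The fallback sets the stereocentre by reduction instead of C–C bond formation; it sets out from 6 (of whatever enantiomeric purity, including material made without catalyst at rt) and comes back at 6. The benzylic alcohol is oxidised with MnO2 (CH2Cl2, rt) to the ketone 1-(5-hydroxy-2-methoxyphenyl)-4-methylpent-3-en-1-one F4. Corey–Bakshi–Shibata reduction with (S)-2-methyl-CBS-oxazaborolidine (10 mol%) and BH3·SMe2 (excess, the phenol consumes one hydride) in THF at −20 °C returns (R)-6; the aryl group is the large substituent, as in the acetophenone precedent.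

**Step 4.** The carbinol of 8 is hindered by the neighbouring ketal and sits gamma to the dienone carbonyl, so acylation may be slow and base could erode the stereocentre; the senecioyl unit can also deconjugate.

The fallback moves the acylation to the arene stage; it sets out from 6 and comes back at 11. Both hydroxyl groups of 6 are esterified (9, DCC, 4-(dimethylamino)pyridine, excess) to (1R)-1-{2-methoxy-5-[(3-methylbut-2-enoyl)oxy]phenyl}-4-methylpent-3-en-1-yl 3-methylbut-2-enoate F5. The much more labile aryl ester is cleaved selectively (K2CO3, MeOH, 0 °C) to (1R)-1-(5-hydroxy-2-methoxyphenyl)-4-methylpent-3-en-1-yl 3-methylbut-2-enoate F6. The step 3 conditions (PhI(OAc)2, MeOH, 0 °C) then convert F6 directly into 11.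

## Further compounds

F1 | step 5 | 2-[(1R)-4-methyl-1-(3-methylbut-2-enoyloxy)pent-3-en-1-yl]cyclohexa-2,5-diene-1,4-dione | CC(C)=CC[C@@H](OC(=O)C=C(C)C)C1=CC(=O)C=CC1=O
F2 | step 5 | (1R)-1-[5,8-dioxo-1,4-bis(trimethylsilyloxy)-1,4,4a,5,8,8a-hexahydro-1,4-epoxynaphthalen-6-yl]-4-methylpent-3-en-1-yl 3-methylbut-2-enoate | CC(C)=CC[C@@H](OC(=O)C=C(C)C)C1=CC(=O)C2C(C1=O)C1(O[Si](C)(C)C)C=CC2(O[Si](C)(C)C)O1
F3 | step 5 | (1R)-1-(5,8-dihydroxy-1,4-dioxo-1,4-dihydronaphthalen-2-yl)-4-methylpent-3-en-1-yl 3-methylbut-2-enoate | CC(C)=CC[C@@H](OC(=O)C=C(C)C)C1=CC(=O)c2c(O)ccc(O)c2C1=O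
F4 | step 1 | 1-(5-hydroxy-2-methoxyphenyl)-4-methylpent-3-en-1-one | COc1ccc(O)cc1C(=O)CC=C(C)C
F5 | step 4 | (1R)-1-{2-methoxy-5-[(3-methylbut-2-enoyl)oxy]phenyl}-4-methylpent-3-en-1-yl 3-methylbut-2-enoate | COc1ccc(OC(=O)C=C(C)C)cc1[C@@H](CC=C(C)C)OC(=O)C=C(C)C
F6 | step 4 | (1R)-1-(5-hydroxy-2-methoxyphenyl)-4-methylpent-3-en-1-yl 3-methylbut-2-enoate | COc1ccc(O)cc1[C@@H](CC=C(C)C)OC(=O)C=C(C)C
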